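**Retrosynthetic overview**
- The target comes from a fully protected bis-indole by removal of one N-tosyl and three O-TBS groups.
- Only one ring is built, and it is built last: the pyrrole ring of the tryptophol unit, by Larock annulation of 2-iodoaniline with an internal alkyne. The 3-indolyl ring is carried intact from methyl indole-3-acetate.
- The internal alkyne comes from a 1,1-dibromo-olefin, whose Corey–Fuchs lithium acetylide is trapped in the same flask with ethylene oxide; the dibromo-olefin comes from an aldehyde.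
- The aldehyde comes from an Evans syn-aldol adduct. This is the key C–C bond (methine carbon to carbinol carbon) and sets both stereocentres, from an N-(1-tosylindol-3-ylacetyl)oxazolidinone and TBSOCH2CHO.
- The imide comes from methyl indole-3-acetate and (S)-4-benzyl-2-oxazolidinone.

Assumption: the SMILES is read as (2S,3R)-3-[3-(2-hydroxyethyl)-1H-indol-2-yl]-3-(1H-indol-3-yl)propane-1,2-diol; descriptor changes along the route (for example S to R at the aryl-bearing carbon) come from CIP priorities only, the geometry set in step 4 is never altered. Tosyl = 4-methylbenzenesulfonyl, TBS = tert-butyldimethylsilyl.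

**Route**

Step 1
Reactants: 1 methyl 2-(1H-indol-3-yl)acetate
Product: 3 methyl 2-(1-tosyl-1H-indol-3-yl)acetate, via sodium indolide 2 (not isolated)
Conditions: NaH (1.1 equiv), DMF, 0 °C, 30 min; then TsCl (1.1 equiv), 0 °C → rt
Reagents that add atoms: p-toluenesulfonyl chloride (TsCl), Cc1ccc(cc1)S(Cl)(=O)=O
Why: The indole N–H is the most acidic site, so the N-sodio salt forms and is N-sulfonylated, masking the indole as an electron-poor sulfonamide that tolerates the later enolisation, hydride, oxidation and palladium steps.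

Step 2
Reactants: 3 methyl 2-(1-tosyl-1H-indol-3-yl)acetate
Product: 4 2-(1-tosyl-1H-indol-3-yl)acetic acid
Conditions: LiOH·H2O (2 equiv), THF/H2O 3:1, 0 °C → rt; then 1 M HCl to pH 3
Reagents that add atoms: lithium hydroxide, [Li+].[OH-]
Why: Ester saponification at room temperature is much faster than hydroxide attack on the N-sulfonyl group, giving the free acid for auxiliary attachment.

Step 3
Reactants: 4 2-(1-tosyl-1H-indol-3-yl)acetic acid; 5 (S)-4-benzyl-1,3-oxazolidin-2-one
Product: 7 (S)-4-benzyl-3-[2-(1-tosyl-1H-indol-3-yl)acetyl]-1,3-oxazolidin-2-one, via mixed pivalic anhydride 6 (not isolated)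
Conditions: PivCl (1.1 equiv), Et3N (2.5 equiv), THF, −20 °C, 1 h; then LiCl (1.1 equiv), 5 (1.0 equiv), −20 °C → rt
Reagents that add atoms: none
Why: N-Acylation of the oxazolidinone through the mixed pivalic anhydride with LiCl/Et3N activation attaches the Evans auxiliary without strong base, attack occurring at the less hindered arylacetyl carbonyl.

Step 4
Reactants: 7 (S)-4-benzyl-3-[2-(1-tosyl-1H-indol-3-yl)acetyl]-1,3-oxazolidin-2-one; 8 2-(tert-butyldimethylsilyloxy)acetaldehyde
Product: 11 (S)-4-benzyl-3-[(2S,3S)-4-(tert-butyldimethylsilyloxy)-3-hydroxy-2-(1-tosyl-1H-indol-3-yl)butanoyl]-1,3-oxazolidin-2-one, via Z-dibutylboron enolate 9 (not isolated), via dibutylboron aldolate 10 (not isolated)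
Conditions: Bu2BOTf (1.2 equiv), iPr2NEt (1.4 equiv), CH2Cl2, 0 °C, 45 min; 8 (1.3 equiv), −78 °C → 0 °C; pH 7 phosphate buffer/MeOH, 30% H2O2, 0 °C
Reagents that add atoms: none
Why: Evans syn-aldol reaction, in which soft enolisation gives the Z-boron enolate that adds to the aldehyde through a closed Zimmerman–Traxler chair on the face opposite the benzyl group, forming the key C–C bond and setting both stereocentres as (2S,3S), the syn pair that becomes 3R,2S of the target.

Step 5
Reactants: 11 aldol adduct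
Product: 12 (S)-4-benzyl-3-[(2S,3S)-3,4-bis(tert-butyldimethylsilyloxy)-2-(1-tosyl-1H-indol-3-yl)butanoyl]-1,3-oxazolidin-2-one
Conditions: TBSOTf (1.3 equiv), 2,6-lutidine (2 equiv), CH2Cl2, −78 → 0 °C
Reagents that add atoms: tert-butyldimethylsilyl triflate (TBSOTf), CC(C)(C)[Si](C)(C)OS(=O)(=O)C(F)(F)F
Why: O-Silylation of the secondary alcohol with a silyl triflate and a hindered base shuts down retro-aldol and β-elimination in the following steps without touching the stereocentres.

Step 6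
Reactants: 12 bis-TBS imide
Product: 13 (2R,3S)-3,4-bis(tert-butyldimethylsilyloxy)-2-(1-tosyl-1H-indol-3-yl)butan-1-ol
Conditions: LiBH4 (2 equiv), MeOH (2 equiv), THF, 0 °C; aqueous work-up
Reagents that add atoms: none
Why: Hydride reduction of the imide carbonyl (reductive auxiliary removal) releases the primary alcohol and the recyclable oxazolidinone under non-enolising conditions, so the α-stereocentre is retained.

Step 7
Reactants: 13 primary alcohol
Product: 14 (2S,3S)-3,4-bis(tert-butyldimethylsilyloxy)-2-(1-tosyl-1H-indol-3-yl)butanal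
Conditions: Dess–Martin periodinane (1.5 equiv), NaHCO3 (5 equiv), CH2Cl2, 0 °C → rt, 1 h; short silica pad, used at once
Reagents that add atoms: none
Why: Dess–Martin oxidation under bicarbonate buffer is fast and free of amine base, so the α-indolyl aldehyde forms without enolisation and is carried on crude.

Step 8
Reactants: 14 aldehyde
Product: 15 3-[(3S,4S)-1,1-dibromo-4,5-bis(tert-butyldimethylsilyloxy)pent-1-en-3-yl]-1-tosyl-1H-indole
Conditions: CBr4 (2 equiv), PPh3 (4 equiv), CH2Cl2, 0 °C, 15 min; then 14, 2,6-lutidine (2 equiv), −20 → 0 °C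
Reagents that add atoms: carbon tetrabromide, BrC(Br)(Br)Br
Why: Ramirez dibromo-olefination (first stage of the Corey–Fuchs sequence) is a Wittig reaction of the non-basic ylide Ph3P=CBr2 that adds one carbon without epimerising the α-centre.

Step 9
Reactants: 15 dibromo-olefin
Product: 17 (5S,6S)-6,7-bis(tert-butyldimethylsilyloxy)-5-(1-tosyl-1H-indol-3-yl)hept-3-yn-1-ol, via lithium acetylide 16 (not isolated)
Conditions: n-BuLi (2.05 equiv), THF, −78 °C, 1 h; BF3·OEt2 (2 equiv), −78 °C, 10 min; ethylene oxide (5 equiv, THF solution), −78 °C, 2 h; sat. aq. NH4Cl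
Reagents that add atoms: ethylene oxide, C1CO1
Why: Corey–Fuchs alkyne synthesis with trapping in the same flask (Yamaguchi-type alkynylation), in which bromine–lithium exchange, loss of LiBr with 1,2-hydrogen shift and metalation by the second equivalent of n-BuLi give the lithium acetylide, which uses up all the base before it can touch the N-tosylindole and then opens BF3-activated ethylene oxide by SN2 attack at −78 °C to add the two carbons of the hydroxyethyl chain.

Step 10
Reactants: 17 homopropargylic alcohol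
Product: 18 3-[(5S,6S)-1,6,7-tris(tert-butyldimethylsilyloxy)hept-3-yn-5-yl]-1-tosyl-1H-indole
Conditions: TBSCl (1.2 equiv), imidazole (2.5 equiv), DMF, rt
Reagents that add atoms: tert-butyldimethylsilyl chloride (TBSCl), CC(C)(C)[Si](C)(C)Cl
Why: Routine silylation of the primary alcohol removes a free hydroxyl that could coordinate palladium and perturb the regiochemistry of the annulation.

Step 11
Reactants: 18 internal alkyne; 19 2-iodoaniline
Product: 20 3-{(1R,2S)-2,3-bis(tert-butyldimethylsilyloxy)-1-[3-(2-(tert-butyldimethylsilyloxy)ethyl)-1H-indol-2-yl]propyl}-1-tosyl-1H-indole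
Conditions: Pd(OAc)2 (10 mol %), LiCl (1 equiv), K2CO3 (3 equiv), 19 (1.5 equiv), DMF, 100 °C
Reagents that add atoms: none
Why: Larock heteroannulation, in which oxidative addition of the carbon–iodine bond to zerovalent palladium (from Pd(OAc)2), syn-carbopalladation placing the aryl group on the less hindered alkyne carbon and C–N reductive elimination build the pyrrole ring with the branched substituent at C2 and the silyloxyethyl chain at C3, the sp3 stereocentres not being involved.

Step 12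
Reactants: 20 protected bis-indole
Product: 21 (2S,3R)-3-[3-(2-hydroxyethyl)-1H-indol-2-yl]-3-(1-tosyl-1H-indol-3-yl)propane-1,2-diol
Conditions: TBAF (4.5 equiv), THF, 0 °C → rt
Reagents that add atoms: none
Why: Fluoride-mediated desilylation cleaves the three Si–O bonds at room temperature while the N-sulfonyl group (lost to fluoride only at reflux) stays, and no acid is used that could ionise the bis-indolylmethine.

Step 13
Reactants: 21 N-tosyl triol
Product: 22 Colletotryptin A, (2S,3R)-3-[3-(2-hydroxyethyl)-1H-indol-2-yl]-3-(1H-indol-3-yl)propane-1,2-diol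
Conditions: Mg turnings (15 equiv), MeOH, rt, sonication; aqueous work-up
Reagents that add atoms: none
Why: Single-electron reductive desulfonylation by magnesium in methanol cleaves the N–S bond under non-acidic conditions that leave the alcohols, both indoles and both stereocentres untouched.

**Compound list**

1 | methyl 2-(1H-indol-3-yl)acetate | COC(=O)Cc1c[nH]c2ccccc12 | starting material
2 | sodium salt of 1 (N-sodio indolide, formed in the flask) | COC(=O)Cc1c[n-]c2ccccc12.[Na+] | intermediate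
3 | methyl 2-(1-tosyl-1H-indol-3-yl)acetate | COC(=O)Cc1cn(S(=O)(=O)c2ccc(C)cc2)c2ccccc12 | intermediate
4 | 2-(1-tosyl-1H-indol-3-yl)acetic acid | OC(=O)Cc1cn(S(=O)(=O)c2ccc(C)cc2)c2ccccc12 | intermediate
5 | (S)-4-benzyl-1,3-oxazolidin-2-one | O=C1N[C@@H](Cc2ccccc2)CO1 | starting material
6 | pivalic 2-(1-tosyl-1H-indol-3-yl)acetic mixed anhydride (formed in the flask) | CC(C)(C)C(=O)OC(=O)Cc1cn(S(=O)(=O)c2ccc(C)cc2)c2ccccc12 | intermediate
7 | (S)-4-benzyl-3-[2-(1-tosyl-1H-indol-3-yl)acetyl]-1,3-oxazolidin-2-one | O=C(Cc1cn(S(=O)(=O)c2ccc(C)cc2)c2ccccc12)N1[C@@H](Cc2ccccc2)COC1=O | intermediate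
8 | 2-(tert-butyldimethylsilyloxy)acetaldehyde | O=CCO[Si](C)(C)C(C)(C)C | starting material
9 | Z-dibutylboron enolate of 7 (formed in the flask) | CCCCB(CCCC)O/C(=C\c1cn(S(=O)(=O)c2ccc(C)cc2)c2ccccc12)N1[C@@H](Cc2ccccc2)COC1=O | intermediate
10 | O-dibutylboryl aldolate of 11 (formed in the flask) | O=C([C@@H](c1cn(S(=O)(=O)c2ccc(C)cc2)c2ccccc12)[C@H](OB(CCCC)CCCC)CO[Si](C)(C)C(C)(C)C)N1[C@@H](Cc2ccccc2)COC1=O | intermediate
11 | (S)-4-benzyl-3-[(2S,3S)-4-(tert-butyldimethylsilyloxy)-3-hydroxy-2-(1-tosyl-1H-indol-3-yl)butanoyl]-1,3-oxazolidin-2-one | O=C([C@@H](c1cn(S(=O)(=O)c2ccc(C)cc2)c2ccccc12)[C@H](O)CO[Si](C)(C)C(C)(C)C)N1[C@@H](Cc2ccccc2)COC1=O | intermediate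
12 | (S)-4-benzyl-3-[(2S,3S)-3,4-bis(tert-butyldimethylsilyloxy)-2-(1-tosyl-1H-indol-3-yl)butanoyl]-1,3-oxazolidin-2-one | O=C([C@@H](c1cn(S(=O)(=O)c2ccc(C)cc2)c2ccccc12)[C@H](O[Si](C)(C)C(C)(C)C)CO[Si](C)(C)C(C)(C)C)N1[C@@H](Cc2ccccc2)COC1=O | intermediate
13 | (2R,3S)-3,4-bis(tert-butyldimethylsilyloxy)-2-(1-tosyl-1H-indol-3-yl)butan-1-ol | OC[C@@H](c1cn(S(=O)(=O)c2ccc(C)cc2)c2ccccc12)[C@H](O[Si](C)(C)C(C)(C)C)CO[Si](C)(C)C(C)(C)C | intermediate
14 | (2S,3S)-3,4-bis(tert-butyldimethylsilyloxy)-2-(1-tosyl-1H-indol-3-yl)butanal | O=C[C@@H](c1cn(S(=O)(=O)c2ccc(C)cc2)c2ccccc12)[C@H](O[Si](C)(C)C(C)(C)C)CO[Si](C)(C)C(C)(C)C | intermediate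
15 | 3-[(3S,4S)-1,1-dibromo-4,5-bis(tert-butyldimethylsilyloxy)pent-1-en-3-yl]-1-tosyl-1H-indole | BrC(Br)=C[C@@H](c1cn(S(=O)(=O)c2ccc(C)cc2)c2ccccc12)[C@H](O[Si](C)(C)C(C)(C)C)CO[Si](C)(C)C(C)(C)C | intermediate
16 | lithium (3S,4S)-4,5-bis(tert-butyldimethylsilyloxy)-3-(1-tosyl-1H-indol-3-yl)pent-1-yn-1-ide (lithium acetylide, formed in the flask) | [Li]C#C[C@@H](c1cn(S(=O)(=O)c2ccc(C)cc2)c2ccccc12)[C@H](O[Si](C)(C)C(C)(C)C)CO[Si](C)(C)C(C)(C)C | intermediate
17 | (5S,6S)-6,7-bis(tert-butyldimethylsilyloxy)-5-(1-tosyl-1H-indol-3-yl)hept-3-yn-1-ol | OCCC#C[C@@H](c1cn(S(=O)(=O)c2ccc(C)cc2)c2ccccc12)[C@H](O[Si](C)(C)C(C)(C)C)CO[Si](C)(C)C(C)(C)C | intermediate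
18 | 3-[(5S,6S)-1,6,7-tris(tert-butyldimethylsilyloxy)hept-3-yn-5-yl]-1-tosyl-1H-indole | CC(C)(C)[Si](C)(C)OCCC#C[C@@H](c1cn(S(=O)(=O)c2ccc(C)cc2)c2ccccc12)[C@H](O[Si](C)(C)C(C)(C)C)CO[Si](C)(C)C(C)(C)C | intermediate
19 | 2-iodoaniline | Nc1ccccc1I | starting material
20 | 3-{(1R,2S)-2,3-bis(tert-butyldimethylsilyloxy)-1-[3-(2-(tert-butyldimethylsilyloxy)ethyl)-1H-indol-2-yl]propyl}-1-tosyl-1H-indole | CC(C)(C)[Si](C)(C)OCCc1c([C@@H](c2cn(S(=O)(=O)c3ccc(C)cc3)c3ccccc23)[C@H](O[Si](C)(C)C(C)(C)C)CO[Si](C)(C)C(C)(C)C)[nH]c2ccccc12 | intermediate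
21 | (2S,3R)-3-[3-(2-hydroxyethyl)-1H-indol-2-yl]-3-(1-tosyl-1H-indol-3-yl)propane-1,2-diol | OCCc1c([C@@H](c2cn(S(=O)(=O)c3ccc(C)cc3)c3ccccc23)[C@H](O)CO)[nH]c2ccccc12 | intermediate
22 | Colletotryptin A, (2S,3R)-3-[3-(2-hydroxyethyl)-1H-indol-2-yl]-3-(1H-indol-3-yl)propane-1,2-diol | OCCc1c([C@@H](c2c[nH]c3ccccc23)[C@H](O)CO)[nH]c2ccccc12 | target

**Totals**

Total step count: 13. Longest linear sequence: 13 steps (1 → 22).

**Steps most likely to fail, with fallbacks**

Step 11 (Larock annulation). The alkyne is very hindered, so insertion may be slow, and the regiochemistry rests only on the steric difference between the two alkyne substituents. The fallback sets out from 15. n-BuLi (2.05 equiv, THF, −78 °C) gives lithium acetylide 16 as in step 9, and ZnCl2 (1.2 equiv, −78 → 0 °C) turns it into [(3R,4S)-4,5-bis(tert-butyldimethylsilyloxy)-3-(1-tosyl-1H-indol-3-yl)pent-1-yn-1-yl]zinc chloride F1 (same geometry as 16; the descriptor changes only because zinc raises the CIP rank of the alkynyl group). Negishi coupling in the same flask with 19 (Pd(PPh3)4 5 mol %, THF, rt → 40 °C) gives 2-[(3S,4S)-4,5-bis(tert-butyldimethylsilyloxy)-3-(1-tosyl-1H-indol-3-yl)pent-1-yn-1-yl]aniline F2, in which the aryl–alkyne bond fixes the regiochemistry. Cyclisation of the amine onto the alkyne (PdCl2(MeCN)2 10 mol %, dry MeCN, 80 °C) gives 3-[(1R,2S)-2,3-bis(tert-butyldimethylsilyloxy)-1-(1H-indol-2-yl)propyl]-1-tosyl-1H-indole F3. C3-hydroxyethylation of its indolylmagnesium salt (EtMgBr, then ethylene oxide, toluene/THF, 0 °C → rt, the classical tryptophol synthesis) gives 2-{2-[(1R,2S)-2,3-bis(tert-butyldimethylsilyloxy)-1-(1-tosyl-1H-indol-3-yl)propyl]-1H-indol-3-yl}ethanol F4. TBAF in THF then removes the two silyl groups and the fallback comes back to the route at 21.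

Step 9 (butyllithium on 15 and trapping in the same flask). Any excess n-BuLi can lithiate C2 of the N-tosylindole or attack sulfur, the carbenoid can go astray, and the LiBr set free can open BF3-activated ethylene oxide in competition with the acetylide. The fallback sets out from 14. Colvin homologation with lithiated trimethylsilyldiazomethane (TMSCHN2, LiN(iPr)2, THF, −78 → 0 °C; addition, Peterson elimination, 1,2-hydrogen shift of the alkylidene carbene) turns the aldehyde in one operation into 3-[(3S,4S)-4,5-bis(tert-butyldimethylsilyloxy)pent-1-yn-3-yl]-1-tosyl-1H-indole F5, which is isolated and by-passes 15. Deprotonation with exactly one equivalent of n-BuLi (THF, −78 °C) then gives lithium acetylide 16 free of LiBr and 1-bromobutane, and BF3·OEt2 and ethylene oxide as in step 9 bring the fallback back to the route at 17.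

Step 7 (oxidation to the α-indolyl aldehyde). Partial epimerisation at C2 or β-elimination of silanol can occur under the acetic acid and iodinane by-products or on silica. The fallback sets out from 12. Displacement of the auxiliary with lithium ethanethiolate (EtSH, n-BuLi, THF, 0 °C) gives S-ethyl (2S,3S)-3,4-bis(tert-butyldimethylsilyloxy)-2-(1-tosyl-1H-indol-3-yl)butanethioate F6. Fukuyama reduction (Et3SiH, 10% Pd/C, acetone, rt) then delivers the aldehyde under neutral, non-oxidative conditions and comes back to the route at 14, by-passing 13.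

**Further compounds**

F1 | step 11 | [(3R,4S)-4,5-bis(tert-butyldimethylsilyloxy)-3-(1-tosyl-1H-indol-3-yl)pent-1-yn-1-yl]zinc chloride | Cl[Zn]C#C[C@@H](c1cn(S(=O)(=O)c2ccc(C)cc2)c2ccccc12)[C@H](O[Si](C)(C)C(C)(C)C)CO[Si](C)(C)C(C)(C)C
F2 | step 11 | 2-[(3S,4S)-4,5-bis(tert-butyldimethylsilyloxy)-3-(1-tosyl-1H-indol-3-yl)pent-1-yn-1-yl]aniline | Nc1ccccc1C#C[C@@H](c1cn(S(=O)(=O)c2ccc(C)cc2)c2ccccc12)[C@H](O[Si](C)(C)C(C)(C)C)CO[Si](C)(C)C(C)(C)C
F3 | step 11 | 3-[(1R,2S)-2,3-bis(tert-butyldimethylsilyloxy)-1-(1H-indol-2-yl)propyl]-1-tosyl-1H-indole | c1ccc2[nH]c(cc2c1)[C@@H](c1cn(S(=O)(=O)c2ccc(C)cc2)c2ccccc12)[C@H](O[Si](C)(C)C(C)(C)C)CO[Si](C)(C)C(C)(C)C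
F4 | step 11 | 2-{2-[(1R,2S)-2,3-bis(tert-butyldimethylsilyloxy)-1-(1-tosyl-1H-indol-3-yl)propyl]-1H-indol-3-yl}ethanol | OCCc1c([C@@H](c2cn(S(=O)(=O)c3ccc(C)cc3)c3ccccc23)[C@H](O[Si](C)(C)C(C)(C)C)CO[Si](C)(C)C(C)(C)C)[nH]c2ccccc12
F5 | step 9 | 3-[(3S,4S)-4,5-bis(tert-butyldimethylsilyloxy)pent-1-yn-3-yl]-1-tosyl-1H-indole | C#C[C@@H](c1cn(S(=O)(=O)c2ccc(C)cc2)c2ccccc12)[C@H](O[Si](C)(C)C(C)(C)C)CO[Si](C)(C)C(C)(C)C
F6 | step 7 | S-ethyl (2S,3S)-3,4-bis(tert-butyldimethylsilyloxy)-2-(1-tosyl-1H-indol-3-yl)butanethioate | CCSC(=O)[C@@H](c1cn(S(=O)(=O)c2ccc(C)cc2)c2ccccc12)[C@H](O[Si](C)(C)C(C)(C)C)CO[Si](C)(C)C(C)(C)C
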